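Cuts: ring A is taken back to its 5,8-dihydro level, then C4a–C5 and C8a–C8 are cut together. This leaves 2,3-dimethoxybutadiene and a ring B cyclohexyne (C4a≡C8a). The C1–aryl bond is cut next, and the Si and OTf handles on C8a and C4a last.
Enabling feature: the fusion carbons C4a and C8a carry no stereochemistry, and ring A is symmetric about the axis through the C4a–C8a and C6–C7 bonds (H on C5/C8, OMe on C6/C7). A symmetric diene therefore fits the unsymmetrical alkyne in only one way, and the C1–C2–C3 triad of ring B lies outside the reacting π bond.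
That triad (C1 aryl trans to the cis methyls on C2 and C3) is what anti conjugate addition leaves on a cis-4,5-dimethylcyclohex-2-enone whose carbonyl carbon is C4a and whose α-carbon is C8a. Silicon is placed on that α-carbon before the aryl group arrives, so the enolate is triflated directly to the vicinal silyl triflate.
Forward order: ring B is present from the start (the cyclohexene of tetrahydrophthalic anhydride), the pendant aryl ring is joined at C1, and ring A is closed last by [4+2] cycloaddition and then aromatised.
Stereochemistry: cis C2/C3 comes from the cis-fused meso anhydride, the absolute configuration from chiral lithium amide desymmetrisation of a meso epoxide, and C1 from substrate-controlled cuprate attack opposite both methyls.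

Key step: step 11

Assumption: the lithium amide of the (R)-diamine is taken to distinguish the enantiotopic protons of epoxide 5 as it does for cyclohexene oxide, keeping the R-configured oxirane carbon as the carbinol; if the sense were reversed, the (S)-diamine would be used with nothing else changed.

Step 1
Reactants: 1 cis-1,2,3,6-tetrahydrophthalic anhydride (meso)
Product: 2 cis-cyclohex-4-ene-1,2-diyldimethanol (meso)
Conditions: LiAlH4, THF, 0 °C to reflux; aqueous work-up
Reagents that add atoms: none
Why: LiAlH4 reduction of a cyclic anhydride to the 1,4-diol leaves the isolated alkene and the two ring CH centres untouched, so the cis relationship bought with 1 (the future C2 and C3 methyls) is kept.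

Step 2
Reactants: 2 cis-cyclohex-4-ene-1,2-diyldimethanol
Product: 3 cis-cyclohex-4-ene-1,2-diylbis(methylene) dimethanesulfonate (meso)
Conditions: MsCl, Et3N, CH2Cl2, 0 °C
Reagents that add atoms: methanesulfonyl chloride, CS(=O)(=O)Cl
Why: Standard mesylation of primary alcohols turns both hydroxyls into leaving groups without involving a stereocentre.

Step 3
Reactants: 3 cis-cyclohex-4-ene-1,2-diylbis(methylene) dimethanesulfonate
Product: 4 cis-4,5-dimethylcyclohexene (meso)
Conditions: LiAlH4, Et2O, reflux; aqueous work-up; distillation
Reagents that add atoms: none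
Why: SN2 displacement of primary sulfonates by hydride (reductive deoxygenation with LiAlH4) converts both CH2OMs arms into methyl groups with the ring stereocentres as spectators, and the volatile hydrocarbon is collected by distillation.

Step 4
Reactants: 4 cis-4,5-dimethylcyclohexene
Product: 5 (1R,3R,4S,6S)-3,4-dimethyl-7-oxabicyclo[4.1.0]heptane (meso, oxygen anti to both methyls)
Conditions: mCPBA, CH2Cl2, 0 °C; chromatographic removal of the minor syn epoxide
Reagents that add atoms: 3-chloroperoxybenzoic acid, OOC(=O)c1cccc(Cl)c1
Why: In this Prilezhaev epoxidation the peracid approaches the half-chair on the face opposite the pseudoaxial homoallylic methyl, so both new C–O centres should be set mainly anti to the methyls by substrate control, and the minor syn epoxide must be removed because steps 5 and 6 would turn it into the enantiomeric enone.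

Step 5
Reactants: 5 (1R,3R,4S,6S)-3,4-dimethyl-7-oxabicyclo[4.1.0]heptane
Product: 6 (1R,4R,5R)-4,5-dimethylcyclohex-2-en-1-ol (hydroxyl trans to the two cis methyls)
Conditions: (R)-1-(pyrrolidin-2-ylmethyl)pyrrolidine, n-BuLi, THF, 0 °C; then 5, 0 °C to rt; aqueous work-up (diamine recovered by acid extraction)
Reagents that add atoms: none
Why: In this enantioselective β-elimination (chiral lithium amide rearrangement of a meso epoxide) the amide binds the oxirane oxygen and removes one of the two enantiotopic syn pseudoaxial protons through a cyclic transition state, so one oxirane carbon survives as the (R)-carbinol, the formerly equivalent methyl carbons become (4R,5R), and the absolute configuration of the whole route is fixed here.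

Step 6
Reactants: 6 (1R,4R,5R)-4,5-dimethylcyclohex-2-en-1-ol
Product: 7 (4R,5R)-4,5-dimethylcyclohex-2-en-1-one
Conditions: Dess–Martin periodinane, CH2Cl2, rt
Reagents that add atoms: none
Why: Dess–Martin oxidation of a secondary allylic alcohol runs under near-neutral conditions that remove the now superfluous carbinol centre and cannot epimerise C4 or C5.

Step 7
Reactants: 7 (4R,5R)-4,5-dimethylcyclohex-2-en-1-one
Product: 8 (4R,5R)-2-iodo-4,5-dimethylcyclohex-2-en-1-one
Conditions: I2, pyridine–CH2Cl2, 0 °C to rt
Reagents that add atoms: iodine, [I][I]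
Why: The α-iodination of an enone by conjugate addition of pyridine, iodination of the enolate and elimination (Baylis–Hillman-type mechanism) involves only C2 and C3 and uses a base too weak to deprotonate the γ-stereocentre C4.

Step 8
Reactants: 8 (4R,5R)-2-iodo-4,5-dimethylcyclohex-2-en-1-one
Product: 9 (8R,9R)-6-iodo-8,9-dimethyl-1,4-dioxaspiro[4.5]dec-6-ene
Conditions: TMSOCH2CH2OTMS, TMSOTf (cat.), CH2Cl2, −78 to −20 °C; pyridine quench
Reagents that add atoms: 1,2-bis(trimethylsilyloxy)ethane, C[Si](C)(C)OCCO[Si](C)(C)C
Why: Noyori ketalisation is aprotic and kinetically controlled at low temperature, so the double bond should not migrate towards the methyl-bearing γ-carbon, a migration that hot acidic glycol conditions could cause and that would erase that stereocentre.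

Step 9
Reactants: 9 (8R,9R)-6-iodo-8,9-dimethyl-1,4-dioxaspiro[4.5]dec-6-ene
Product: 12 (4R,5R)-4,5-dimethyl-2-(triethylsilyl)cyclohex-2-en-1-one, via vinyllithium 10 (not isolated), via silyl ketal 11 (not isolated)
Conditions: t-BuLi (2 equiv), Et2O, −78 °C; Et3SiCl, −78 °C to rt; then 1 M aq HCl, THF, rt
Reagents that add atoms: chlorotriethylsilane, CC[Si](Cl)(CC)CC; water, O
Why: Iodine–lithium exchange on a 2-halo enone ketal, silylation of the vinyllithium and mild dioxolane hydrolysis form the established route to 2-silyl enones, the alkene position is retained throughout, and no stereocentre takes part.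

Step 10
Reactants: 12 (4R,5R)-4,5-dimethyl-2-(triethylsilyl)cyclohex-2-en-1-one; 13 4-bromo-1,2-dimethoxybenzene
Product: 17 (3R,4R,5R)-3-(3,4-dimethoxyphenyl)-4,5-dimethyl-2-(triethylsilyl)cyclohex-1-en-1-yl trifluoromethanesulfonate, via 3,4-dimethoxyphenyllithium 14 (not isolated), via lithium diarylcuprate 15 (not isolated), via lithium silyl enolate 16 (not isolated)
Conditions: 13, n-BuLi, THF, −78 °C; CuI (0.5 equiv per ArLi), −40 °C; 12, −78 to −20 °C; then N-(5-chloropyridin-2-yl)bis(trifluoromethanesulfonimide) (Comins' reagent), −78 °C to rt; aq NH4Cl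
Reagents that add atoms: Comins' reagent, FC(F)(F)S(=O)(=O)N(c1ccc(Cl)cn1)S(=O)(=O)C(F)(F)F
Why: This is a Gilman cuprate conjugate addition to an α-silyl enone with trapping of the regiodefined enolate as its enol triflate, in which the aryl group enters axially on the half-chair that has the C4 methyl pseudoaxial and the C5 methyl equatorial, that is on the face opposite both methyls, so the new centre C3 (tetralin C1) is set trans to the adjacent methyl, and the enolate double bond forms between the carbonyl carbon and the silicon-bearing carbon, which places Si and OTf vicinal on one alkene with no regiochemical choice.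

Step 11
Reactants: 17 (3R,4R,5R)-3-(3,4-dimethoxyphenyl)-4,5-dimethyl-2-(triethylsilyl)cyclohex-1-en-1-yl trifluoromethanesulfonate; 18 2,3-dimethoxybuta-1,3-diene
Product: 20 (1R,2R,3R)-1-(3,4-dimethoxyphenyl)-6,7-dimethoxy-2,3-dimethyl-1,2,3,4,5,8-hexahydronaphthalene, via cyclohexyne 19 (not isolated)
Conditions: CsF, 18 (10 equiv), MeCN, rt, slow addition of 17; neutral work-up, Et3N-deactivated silica
Reagents that add atoms: none
Why: Fluoride attacks the silicon of 17 and the developing vinyl anion at C8a expels the neighbouring triflate, a mild 1,2-elimination that releases cyclohexyne 19 with its triple bond between C4a and C8a. The bent alkyne has a low-lying LUMO and sheds most of its strain in a concerted suprafacial [4+2] cycloaddition with the s-cis form of the electron-rich diene 18, whose termini bond to C4a (new C4a–C5) and to C8a (new C8a–C8). The closest known reactions are the Diels–Alder captures of fluoride-generated cyclohexynes and arynes from silyl triflates by furans, pyrones and isobenzofurans, and the use of 18 with activated alkynes as a veratrole precursor. Ring A closes by intermolecular [4+2] annulation, both σ bonds forming in one step to give a six-membered 1,4-cyclohexadiene bis(enol ether). No stereocentre is created because C5 and C8 are CH2 groups, the two orientations of the symmetric diene on the alkyne are identical so no regiochemistry arises, and C1, C2 and C3 are carried through unchanged. The step needs chemoselective [4+2] capture ahead of the base-induced shift of the propargylic, benzylic C1 hydrogen, [2+2] or ene reaction and oligomerisation, which is secured by the large excess of 18, the slow release of 19 by sparingly soluble CsF and the absence of any stronger base.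

Step 12
Reactants: 20 (1R,2R,3R)-1-(3,4-dimethoxyphenyl)-6,7-dimethoxy-2,3-dimethyl-1,2,3,4,5,8-hexahydronaphthalene
Product: 21 (1R,2R,3R)-1-(3,4-dimethoxyphenyl)-6,7-dimethoxy-2,3-dimethyl-1,2,3,4-tetrahydronaphthalene (target)
Conditions: DDQ (1 equiv), toluene, 0 °C
Reagents that add atoms: none
Why: In this DDQ dehydrogenative aromatisation, hydride abstraction from a doubly allylic CH2 next to an enol ether followed by proton loss should be far faster than attack at the C1 hydrogen, so one equivalent at low temperature should deliver the veratrole ring A with the C1–C2–C3 triad intact.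

Compound list
1 | cis-1,2,3,6-tetrahydrophthalic anhydride (meso) | O=C1OC(=O)[C@@H]2CC=CC[C@H]12 | starting material
2 | cis-cyclohex-4-ene-1,2-diyldimethanol (meso) | OC[C@@H]1CC=CC[C@@H]1CO | intermediate
3 | cis-cyclohex-4-ene-1,2-diylbis(methylene) dimethanesulfonate (meso) | CS(=O)(=O)OC[C@@H]1CC=CC[C@@H]1COS(C)(=O)=O | intermediate
4 | cis-4,5-dimethylcyclohexene (meso) | C[C@@H]1CC=CC[C@@H]1C | intermediate
5 | (1R,3R,4S,6S)-3,4-dimethyl-7-oxabicyclo[4.1.0]heptane (meso, O anti to methyls) | C[C@H]1C[C@@H]2O[C@@H]2C[C@H]1C | intermediate
6 | (1R,4R,5R)-4,5-dimethylcyclohex-2-en-1-ol | C1=C[C@H](O)C[C@@H](C)[C@H]1C | intermediate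
7 | (4R,5R)-4,5-dimethylcyclohex-2-en-1-one | C1=CC(=O)C[C@@H](C)[C@H]1C | intermediate
8 | (4R,5R)-2-iodo-4,5-dimethylcyclohex-2-en-1-one | C1=C(I)C(=O)C[C@@H](C)[C@H]1C | intermediate
9 | (8R,9R)-6-iodo-8,9-dimethyl-1,4-dioxaspiro[4.5]dec-6-ene | C1=C(I)C2(OCCO2)C[C@@H](C)[C@H]1C | intermediate
10 | (8R,9R)-6-lithio-8,9-dimethyl-1,4-dioxaspiro[4.5]dec-6-ene | C1=C([Li])C2(OCCO2)C[C@@H](C)[C@H]1C | intermediate
11 | triethyl[(8R,9R)-8,9-dimethyl-1,4-dioxaspiro[4.5]dec-6-en-6-yl]silane | C1=C([Si](CC)(CC)CC)C2(OCCO2)C[C@@H](C)[C@H]1C | intermediate
12 | (4R,5R)-4,5-dimethyl-2-(triethylsilyl)cyclohex-2-en-1-one | C1=C([Si](CC)(CC)CC)C(=O)C[C@@H](C)[C@H]1C | intermediate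
13 | 4-bromo-1,2-dimethoxybenzene | COc1ccc(Br)cc1OC | starting material
14 | 3,4-dimethoxyphenyllithium | COc1ccc([Li])cc1OC | intermediate
15 | lithium bis(3,4-dimethoxyphenyl)cuprate, Ar2CuLi | [Li+].COc1ccc([Cu-]c2ccc(OC)c(OC)c2)cc1OC | intermediate
16 | lithium (3R,4R,5R)-3-(3,4-dimethoxyphenyl)-4,5-dimethyl-2-(triethylsilyl)cyclohex-1-en-1-olate | COc1ccc([C@@H]2C([Si](CC)(CC)CC)=C(O[Li])C[C@@H](C)[C@H]2C)cc1OC | intermediate
17 | (3R,4R,5R)-3-(3,4-dimethoxyphenyl)-4,5-dimethyl-2-(triethylsilyl)cyclohex-1-en-1-yl trifluoromethanesulfonate | COc1ccc([C@@H]2C([Si](CC)(CC)CC)=C(OS(=O)(=O)C(F)(F)F)C[C@@H](C)[C@H]2C)cc1OC | intermediate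
18 | 2,3-dimethoxybuta-1,3-diene | COC(=C)C(=C)OC | starting material
19 | (3R,4R,5R)-3-(3,4-dimethoxyphenyl)-4,5-dimethylcyclohexyne | COc1ccc([C@@H]2C#CC[C@@H](C)[C@H]2C)cc1OC | intermediate
20 | (1R,2R,3R)-1-(3,4-dimethoxyphenyl)-6,7-dimethoxy-2,3-dimethyl-1,2,3,4,5,8-hexahydronaphthalene | COc1ccc([C@@H]2C3=C(CC(OC)=C(OC)C3)C[C@@H](C)[C@H]2C)cc1OC | intermediate
21 | (1R,2R,3R)-1-(3,4-dimethoxyphenyl)-6,7-dimethoxy-2,3-dimethyl-1,2,3,4-tetrahydronaphthalene | COc1ccc([C@@H]2c3cc(OC)c(OC)cc3C[C@@H](C)[C@H]2C)cc1OC | target

Total step count: 12. Longest linear sequence: 12 steps (1 to 21); 13 and 18 enter as purchased.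

Steps most likely to fail

Step 11.
- **Risk:** capture of the strained alkyne by an acyclic diene with a small s-cis population may be too slow. The shift of the propargylic, benzylic hydrogen to the cyclic allene, [2+2] or ene reaction at a single enol ether double bond, fluoride addition or oligomerisation could then take over.
- **Fallback:** it sets out from 17, forms the same two bonds and replaces the open diene with a locked s-cis diene. Treating 17 with CsF in MeCN in the presence of 3,4-dimethoxyfuran follows the well-known furan trapping of cyclohexynes and should give the oxygen-bridged Diels–Alder adduct F1, as a mixture of bridge orientations that is of no consequence. Reductive deoxygenation of the 7-oxanorbornadiene with low-valent titanium (TiCl4, LiAlH4, Et3N, THF, reflux) removes the bridge and aromatises ring A in one operation. The sequence comes back to the route at 21 and bypasses 20.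

Step 10.
- **Risk:** addition may be sluggish or 1,2-selective at a β-carbon flanked by the triethylsilyl group and the C4 methyl. Facial selectivity may erode, or O-sulfonylation of the crowded enolate may be incomplete.
- **Fallback:** it sets out from 7 and reverses the order in which aryl and silicon arrive.
  - Cuprate 15 with Me3SiCl adds to the unhindered enone 7, anti to both methyls, to give the trimethylsilyl enol ether F2.
  - NBS in THF at −78 °C converts F2 into the 2-bromo ketone F3.
  - Et3SiOTf and Et3N enolise F3 towards the bromine-bearing carbon to give the 2-bromo triethylsilyl enol ether F4.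
  - t-BuLi at −78 °C then triggers bromine–lithium exchange and 1,3 O-to-C silyl migration (retro-Brook rearrangement, as used for α-silyl ketones and for aryne precursors).
  - Silicon is thus delivered intramolecularly to the hindered carbon, and the sequence comes back to the route at enolate 16, which is triflated to 17 as in step 10.

Step 5.
- **Risk:** the enantiotopic protons may be discriminated insufficiently, or α-lithiation of the oxirane may compete, so that the material carried forward is not a single enantiomer.
- **Fallback:** it sets out from 5 and replaces desymmetrisation with resolution.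
  - LiNEt2 in Et2O rearranges 5 to the racemic allylic alcohol, that is 6 together with its enantiomer (1S,4S,5S)-4,5-dimethylcyclohex-2-en-1-ol F5.
  - Steglich esterification (DCC, DMAP) with (S)-2-methoxy-2-phenylacetic acid gives the (1R,4R,5R) ester F6 and the diastereomeric (1S,4S,5S) ester F7, which are separated by chromatography.
  - Methanolysis and hydrolysis of F6 (K2CO3, aq MeOH) comes back to the route at 6.
  - The same esterification can be applied to partly enriched 6 from step 5 to remove the minor enantiomer.

Further compounds
F1 | step 11 | (5R,6R,7R)-5-(3,4-dimethoxyphenyl)-2,3-dimethoxy-6,7-dimethyl-1,4,5,6,7,8-hexahydro-1,4-epoxynaphthalene (both bridge orientations) | COc1ccc([C@@H]2C3=C(C[C@@H](C)[C@H]2C)C2OC3C(OC)=C2OC)cc1OC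
F2 | step 10 | {[(3S,4R,5R)-3-(3,4-dimethoxyphenyl)-4,5-dimethylcyclohex-1-en-1-yl]oxy}trimethylsilane | COc1ccc([C@@H]2C=C(O[Si](C)(C)C)C[C@@H](C)[C@H]2C)cc1OC
F3 | step 10 | (3R,4R,5R)-2-bromo-3-(3,4-dimethoxyphenyl)-4,5-dimethylcyclohexan-1-one (epimers at C2) | COc1ccc([C@@H]2C(Br)C(=O)C[C@@H](C)[C@H]2C)cc1OC
F4 | step 10 | {[(3R,4R,5R)-2-bromo-3-(3,4-dimethoxyphenyl)-4,5-dimethylcyclohex-1-en-1-yl]oxy}triethylsilane | COc1ccc([C@@H]2C(Br)=C(O[Si](CC)(CC)CC)C[C@@H](C)[C@H]2C)cc1OC
F5 | step 5 | (1S,4S,5S)-4,5-dimethylcyclohex-2-en-1-ol | C1=C[C@@H](O)C[C@H](C)[C@@H]1C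
F6 | step 5 | (1R,4R,5R)-4,5-dimethylcyclohex-2-en-1-yl (S)-2-methoxy-2-phenylacetate | C1=C[C@H](OC(=O)[C@@H](OC)c2ccccc2)C[C@@H](C)[C@H]1C
F7 | step 5 | (1S,4S,5S)-4,5-dimethylcyclohex-2-en-1-yl (S)-2-methoxy-2-phenylacetate | C1=C[C@@H](OC(=O)[C@@H](OC)c2ccccc2)C[C@H](C)[C@@H]1C
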